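The pitfall is to read a plateau of left-handed product as a stalled reaction. In the steps thought possible, left-handed product comes through catalyst intermediate A from left-handed substrate, so its ceiling is that substrate's share of the charge, 50.0 %. The question for each flask is whether it reaches this ceiling in time.

| setting | ash | birch | cedar | Saturday's | Tuesday's |
|---|---|---|---|---|---|
| left-handed substrate | 0.20 M | 0.20 M | 0.30 M | 0.20 M | 0.20 M |
| right-handed substrate | 0.20 M | 0.20 M | 0.30 M | 0.20 M | 0.20 M |
| gas | 42 mM (held) | 42 mM (held) | 42 mM (held) | 42 mM (held) | 42 mM (held) |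
| precatalyst | 1.6 mM | 3.6 mM | 2.4 mM | 2.4 mM | 2.4 mM |
| temperature | 48 °C | 64 °C | 48 °C | 70 °C | 40 °C |
| remark | run made earlier | run made earlier | run made earlier |  |  |
| time |  |  |  | 40 h | 40 h |

| run | time / h | left-handed product / % | left-handed substrate / % |
|---|---|---|---|
| ash | 4.00 | 3 | 46 |
| ash | 15.0 | 36 | 10 |
| ash | 30.0 | 52 | 0 |
| ash | 40.0 | 49 | 0 |
| ash | 60.0 | 53 | 2 |
| ash | 72.0 | 45 | 1 |
| ash | 96.0 | 49 | 3 |
| birch | 5.00 | 50 | 0 |
| birch | 10.0 | 52 | 0 |
| birch | 15.0 | 51 | 0 |
| birch | 20.0 | 52 | 0 |
| birch | 25.0 | 52 | 0 |
| birch | 30.0 | 49 | 2 |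
| cedar | 8.00 | 17 | 37 |
| cedar | 15.0 | 39 | 12 |
| cedar | 30.0 | 49 | 0 |
| cedar | 40.0 | 48 | 1 |
| cedar | 96.0 | 52 | 0 |

(standard deviation of a reading: 2 percentage points)

- free catalyst is single-handed; left-handed substrate and right-handed substrate are mirror images of each other, charged as a racemate, each of them at the stated concentration
- at the start none of reagent is dissolved
- steps thought possible: free catalyst + left-handed substrate <-> catalyst intermediate A; free catalyst + right-handed substrate <-> catalyst intermediate B; reagent + catalyst intermediate A -> free catalyst + left-handed product; reagent + catalyst intermediate B -> free catalyst + right-handed product; gas <-> reagent; precatalyst -> free catalyst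

1. the flask with the highest amount of left-handed product, in percent of the left-handed substrate and right-handed substrate together charged ("all alike" if they lie within 1.5 percentage points) (Saturday's / Tuesday's / all alike)
2. final left-handed product, as a percentage of the left-handed substrate and right-handed substrate together charged, in Saturday's
3. final left-handed product, as a percentage of the left-handed substrate and right-handed substrate together charged, in Tuesday's

Tuesday's looks nearly like ash: the same substrates, but colder (40 °C against 48 °C) and with 2.4 mM of precatalyst against 1.6 mM. In ash, left-handed substrate falls from 46 % at 4.00 h to 10 % at 15.0 h, a reading of 0.0327 h⁻¹ as a fraction of the charge. Running that line back, the first reading shows a delay of about 2.78 h.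

I define the clearing time as the delay plus the ceiling divided by that speed, with the delay held and the speed taken in proportion to precatalyst. For ash it is 18.1 h, shorter than 40.0 h, so the reckoning puts ash at the ceiling then, and the reading there is 49 %.

With 2.4 mM at 48 °C, the clearing time is 13.0 h. Ash and cedar stand at 48 °C and birch at 64 °C, so no earlier reading was taken at 40 °C. I assume a stretch by a factor of 3, which gives 38.9 h for Tuesday's, narrowly shorter than 40 h. Saturday's, at 70 °C, is hotter than 48 °C, so I take its clearing time to be below 13.0 h, itself shorter than 40 h. So I commit to the ceiling in both flasks.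

The forecast gives 50 % for Saturday's and 49 % for Tuesday's, where my figure is 50.0 %, and names all alike; of Tuesday's it says: “I expect it to be essentially complete.”

The simulation gives 50.0 % in Saturday's and 50.0 % in Tuesday's, so the answer is all alike.

    free catalyst + left-handed substrate ⇌ catalyst intermediate A (K = 97.0 L mol⁻¹, k = 19000 L mol⁻¹ h⁻¹, Ea = 58.0 kJ mol⁻¹, ΔH = −13.0 kJ mol⁻¹)
    free catalyst + right-handed substrate ⇌ catalyst intermediate B (K = 2.00 L mol⁻¹, k = 7600 L mol⁻¹ h⁻¹, Ea = 52.0 kJ mol⁻¹, ΔH = −64.0 kJ mol⁻¹)
    reagent + catalyst intermediate A → free catalyst + left-handed product (k = 240 L mol⁻¹ h⁻¹, Ea = 42.0 kJ mol⁻¹)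
    reagent + catalyst intermediate B → free catalyst + right-handed product (k = 79.0 L mol⁻¹ h⁻¹, Ea = 70.0 kJ mol⁻¹)
    gas ⇌ reagent, rate k5*(csat - [reagent]) (kL = 100 h⁻¹)
    precatalyst → free catalyst (k = 0.0400 h⁻¹, Ea = 97.0 kJ mol⁻¹)
    (constants at 40 °C)

Tuesday's holds 0 % left-handed substrate at 40.0 h, alongside 6.36 % right-handed product. The same reckoning goes to Saturday's flask read early, at 15 h. Taken with no gain from heat, the clearing time is 13.0 h, shorter than that reading time, so the reckoning puts this reading at the ceiling. Saturday's flask at that time shows 50.0 % left-handed product, with 0 % left-handed substrate and 10.0 % right-handed product.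

The runs were computed with constants of no real substance; the scatter is artificial.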